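Ring B of the target (C4a–C5–C6–C7–C8–C8a, target locants) is a 4,4-disubstituted cyclohexa-2,5-dienone in which C8a is the γ-carbon of the C4a=C5–C6=O enone and C8 the β-carbon of the second enone arm. Everything rests on cutting C5–C6 and C8–C8a: ring B is assembled in one flask from a monocyclic ring A allylstannane and a three-carbon β-methoxyacryloyl chloride. Palladium-catalysed acyl transfer to the allylic CH2 (C5–C6) is followed by deprotonation to an oxido-triene that closes through C8a onto C8 (6π) and expels methoxide, so the dienone and its quaternary methyl centre, set by the neighbouring C1 methyl, appear together.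

Key step: step 9

Remark: atom labels C1 to C8a are the ring locants of the target (C1 = CHMe, C2 = C–O, C6 = ring C=O, C8a = quaternary carbon). The β-methoxy enol ethers of the three-carbon fragment are drawn as (E) isomers; this geometry is lost in the key step and is of no consequence.

Step 1
Reactants: 1 ethyl 2-methyl-4-oxocyclohex-2-ene-1-carboxylate (Hagemann's ester, racemic)
Product: 2 ethyl 2,3-dimethyl-4-oxocyclohex-2-ene-1-carboxylate (racemic)
Conditions: NaOEt, EtOH, 0 °C; MeI, reflux
Reagents that add atoms: iodomethane, CI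
Why: Alkylation of the vinylogous β-keto ester anion of Hagemann's ester occurs at C3, α to the ketone, and the product returns to the conjugated enone under the basic conditions (classical Hagemann's ester alkylation); no stereocentre of the target is set here.

Step 2
Reactants: 2 ethyl 2,3-dimethyl-4-oxocyclohex-2-ene-1-carboxylate
Product: 4 ethyl (3R,4S)-4-hydroxy-2,3-dimethylcyclohex-1-ene-1-carboxylate, via deconjugated keto ester 3 (not isolated)
Conditions: LiN(iPr)2, THF, −78 °C, then AcOH, −78 °C; crude ketone: RuCl[(S,S)-TsDPEN](p-cymene) (1 mol %), HCO2H/Et3N 5:2, CH2Cl2, 25 °C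
Reagents that add atoms: none
Why: Kinetic α-protonation of the extended enolate deconjugates the enone into 3, whose C3–H is a rapidly racemising vinylogous β-keto ester position, so Noyori–Ikariya asymmetric transfer hydrogenation should run as a dynamic kinetic resolution in which hydride adds anti to the pseudoaxial C3 methyl (cis alcohol) and the (S,S)-catalyst selects the (3R) ketone, which sets the future C1 stereocentre and a C2 carbinol (4S) that is inverted in step 14.

Step 3
Reactants: 4 ethyl (3R,4S)-4-hydroxy-2,3-dimethylcyclohex-1-ene-1-carboxylate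
Product: 5 ethyl (3R,4S)-4-{[tert-butyl(dimethyl)silyl]oxy}-2,3-dimethylcyclohex-1-ene-1-carboxylate
Conditions: TBSCl, imidazole, DMF, 25 °C
Reagents that add atoms: tert-butyl(chloro)dimethylsilane, CC(C)(C)[Si](C)(C)Cl
Why: Imidazole-promoted silylation protects the secondary alcohol against the hydride, stannyl anion, acyl chloride and amide base used later and leaves both stereocentres untouched.

Step 4
Reactants: 5 ethyl (3R,4S)-4-{[tert-butyl(dimethyl)silyl]oxy}-2,3-dimethylcyclohex-1-ene-1-carboxylate
Product: 6 [(3R,4S)-4-{[tert-butyl(dimethyl)silyl]oxy}-2,3-dimethylcyclohex-1-en-1-yl]methanol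
Conditions: iBu2AlH (2.2 equiv), CH2Cl2, −78 → 0 °C; aq. KNaC4H4O6 work-up
Reagents that add atoms: none
Why: iBu2AlH reduces the α,β-unsaturated ester by 1,2-hydride delivery to the primary allylic alcohol (the future C5) without touching the tetrasubstituted alkene or the silyl ether.

Step 5
Reactants: 6 [(3R,4S)-4-{[tert-butyl(dimethyl)silyl]oxy}-2,3-dimethylcyclohex-1-en-1-yl]methanol
Product: 8 tributyl{[(3R,4S)-4-{[tert-butyl(dimethyl)silyl]oxy}-2,3-dimethylcyclohex-1-en-1-yl]methyl}stannane, via allylic methanesulfonate 7 (not isolated)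
Conditions: nBuLi, THF, −78 °C; MsCl; then Bu3SnLi (from Bu3SnH and LiN(iPr)2), THF, −78 → −20 °C
Reagents that add atoms: tributylstannane (used as its lithium derivative), CCCC[SnH](CCCC)CCCC
Why: O-Sulfonylation of the lithium alkoxide and SN2 displacement of the primary allylic methanesulfonate by the soft stannyl anion give the allylstannane with the alkene kept between the future C4a and C8a (alkylation of a stannyl anion).

Step 6
Reactants: 9 methyl 3,3-dimethoxypropanoate
Product: 10 methyl 2-(dimethoxymethyl)-3-hydroxy-3-methylbutanoate (racemic)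
Conditions: LiN(iPr)2, THF, −78 °C; acetone, −78 °C; AcOH quench at −78 °C
Reagents that add atoms: acetone, CC(C)=O
Why: Aldol addition of the lithium ester enolate to acetone at low temperature places the tertiary carbinol on the future C7 (the acetal carbon is the future C8); the new α-stereocentre is erased in step 7.

Step 7
Reactants: 10 methyl 2-(dimethoxymethyl)-3-hydroxy-3-methylbutanoate
Product: 11 methyl (2E)-3-methoxy-2-{2-[(triethylsilyl)oxy]propan-2-yl}prop-2-enoate
Conditions: Et3SiOTf (2.5 equiv), Et3N, CH2Cl2, 0 → 25 °C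
Reagents that add atoms: triethylsilyl trifluoromethanesulfonate, CC[Si](CC)(CC)OS(=O)(=O)C(F)(F)F
Why: The silyl triflate ionises the dimethyl acetal and Et3N removes the α-proton, giving the methyl enol ether with loss of Et3SiOMe (silyl-triflate-mediated acetal to enol ether conversion), while the tertiary alcohol is silylated in the same flask.

Step 8
Reactants: 11 methyl (2E)-3-methoxy-2-{2-[(triethylsilyl)oxy]propan-2-yl}prop-2-enoate
Product: 13 (2E)-3-methoxy-2-{2-[(triethylsilyl)oxy]propan-2-yl}prop-2-enoyl chloride, via potassium carboxylate 12 (not isolated)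
Conditions: KOSiMe3, THF, 25 → 50 °C; evaporate; (COCl)2, DMF (cat.), CH2Cl2, 0 °C; used at once
Reagents that add atoms: oxalyl chloride, ClC(=O)C(=O)Cl
Why: Anhydrous silanolate cleavage of the methyl ester gives the dry potassium carboxylate, which oxalyl chloride with catalytic DMF converts into the acyl chloride without free acid, so the tertiary silyl ether survives.

Step 9
Reactants: 8 tributyl{[(3R,4S)-4-{[tert-butyl(dimethyl)silyl]oxy}-2,3-dimethylcyclohex-1-en-1-yl]methyl}stannane; 13 (2E)-3-methoxy-2-{2-[(triethylsilyl)oxy]propan-2-yl}prop-2-enoyl chloride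
Product: 15 (4aR,5R,6S)-6-{[tert-butyl(dimethyl)silyl]oxy}-4a,5-dimethyl-3-{2-[(triethylsilyl)oxy]propan-2-yl}-5,6,7,8-tetrahydronaphthalen-2(4aH)-one, via allyl ketone 14 (not isolated)
Conditions: Pd2(dba)3 (2.5 mol %), P(2-furyl)3 (10 mol %), THF, 50 °C; then −78 °C, KN(SiMe3)2 (2.5 equiv), −78 → 0 °C; AcOH quench
Reagents that add atoms: none
Why: Oxidative addition of zerovalent palladium into the acyl chloride, allyl transfer from tin and reductive elimination at the unhindered CH2 terminus forge C5–C6 and give allyl ketone 14 with the tetrasubstituted alkene fixed at C4a=C8a (Migita–Kosugi–Stille ketone synthesis, as with prenylstannanes). KN(SiMe3)2 then removes the doubly activated C5–H to give an oxido-hexatriene (extended enolate) that bonds from its γ-carbon C8a to C8, a disrotatory 6π electrocyclisation equivalent to a 6-endo vinylogous Michael addition, and β-elimination of methoxide delivers the cross-conjugated dienone; the closest known reaction type is the addition–elimination of enolates to β-alkoxy enones. Ring B is thus closed in the 6π (6-endo-trig) mode. The new quaternary centre C8a is controlled by the adjacent C1 methyl, which sits pseudoaxial because of A(1,2) strain with the C8a methyl and, with the equatorial silyloxy group on the same face, sends C8 to the opposite face (the sense known from annulations of 2,3-dimethylcyclohexanone enolates). The step needs regioselectivity for C8a over C4, which is secured because the alkene is locked between C4a and C8a so that only C5 is deprotonated, and closure through the α-carbon C5 would give a four-membered ring.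

Step 10
Reactants: 15 (4aR,5R,6S)-6-{[tert-butyl(dimethyl)silyl]oxy}-4a,5-dimethyl-3-{2-[(triethylsilyl)oxy]propan-2-yl}-5,6,7,8-tetrahydronaphthalen-2(4aH)-one
Product: 16 (4aR,5R,6S)-6-hydroxy-3-(2-hydroxypropan-2-yl)-4a,5-dimethyl-5,6,7,8-tetrahydronaphthalen-2(4aH)-one
Conditions: HF·pyridine, THF/pyridine, 0 → 25 °C
Reagents that add atoms: none
Why: Fluoride-mediated desilylation under buffered, non-basic conditions removes both silyl ethers; the dienone survives, and the tertiary carbinol cannot dehydrate into the ring because C7 carries no hydrogen.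

Step 11
Reactants: 17 prop-2-yn-1-ol
Product: 18 (2Z)-3-iodo-2-methylprop-2-en-1-ol
Conditions: MeMgBr (2.5 equiv), CuI (10 mol %), THF, −10 → 25 °C; then I2, −78 → 0 °C
Reagents that add atoms: methylmagnesium bromide, C[Mg]Br; iodine, II
Why: Copper-catalysed anti-carbomagnesiation of the magnesium propargyl alkoxide gives a chelated alkenylmagnesium species whose iodinolysis with retention fixes the (Z) geometry (iodine cis to CH2OH).

Step 12
Reactants: 18 (2Z)-3-iodo-2-methylprop-2-en-1-ol
Product: 19 (2Z)-3-iodo-2-methylprop-2-enoic acid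
Conditions: TEMPO (20 mol %), PhI(OAc)2 (2.2 equiv), MeCN/H2O 1:1, 25 °C
Reagents that add atoms: water, O
Why: Oxoammonium-catalysed oxidation takes the primary allylic alcohol through the aldehyde hydrate to the acid without touching the alkenyl iodide or its geometry (TEMPO/hypervalent iodine oxidation).

Step 13
Reactants: 19 (2Z)-3-iodo-2-methylprop-2-enoic acid
Product: 20 (2Z)-2-methyl-3-(methylsulfanyl)prop-2-enoic acid
Conditions: NaSMe (2.2 equiv), CuI (5 mol %), DMF, 0 → 25 °C; then 1 M HCl
Reagents that add atoms: sodium methanethiolate, [Na+].[S-]C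
Why: Copper-catalysed C–S coupling of the alkenyl iodide with thiolate (backed by addition–elimination on the β-iodoacrylate) proceeds with retention, giving the (Z) acid with sulfur cis to the carboxyl group.

Step 14
Reactants: 16 (4aR,5R,6S)-6-hydroxy-3-(2-hydroxypropan-2-yl)-4a,5-dimethyl-5,6,7,8-tetrahydronaphthalen-2(4aH)-one; 20 (2Z)-2-methyl-3-(methylsulfanyl)prop-2-enoic acid
Product: 21 (1R,2R,8aR)-7-(2-hydroxypropan-2-yl)-1,8a-dimethyl-6-oxo-1,2,3,4,6,8a-hexahydronaphthalen-2-yl (2Z)-2-methyl-3-(methylsulfanyl)prop-2-enoate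
Conditions: PPh3, DIAD, toluene, 0 → 25 °C
Reagents that add atoms: none
Why: Mitsunobu esterification activates the secondary alcohol as its oxyphosphonium salt and the carboxylate displaces it by SN2 with inversion, which sets C2 (R) trans to the C1 methyl, while the tertiary alcohol cannot react.

Compound list
1 | ethyl 2-methyl-4-oxocyclohex-2-ene-1-carboxylate (Hagemann's ester, racemic) | CCOC(=O)C1CCC(=O)C=C1C | starting material
2 | ethyl 2,3-dimethyl-4-oxocyclohex-2-ene-1-carboxylate (racemic) | CCOC(=O)C1CCC(=O)C(C)=C1C | intermediate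
3 | ethyl 2,3-dimethyl-4-oxocyclohex-1-ene-1-carboxylate (racemic, not isolated) | CCOC(=O)C1=C(C)C(C)C(=O)CC1 | intermediate
4 | ethyl (3R,4S)-4-hydroxy-2,3-dimethylcyclohex-1-ene-1-carboxylate | O[C@H]1CCC(C(=O)OCC)=C(C)[C@H]1C | intermediate
5 | ethyl (3R,4S)-4-{[tert-butyl(dimethyl)silyl]oxy}-2,3-dimethylcyclohex-1-ene-1-carboxylate | CC(C)(C)[Si](C)(C)O[C@H]1CCC(C(=O)OCC)=C(C)[C@H]1C | intermediate
6 | [(3R,4S)-4-{[tert-butyl(dimethyl)silyl]oxy}-2,3-dimethylcyclohex-1-en-1-yl]methanol | CC(C)(C)[Si](C)(C)O[C@H]1CCC(CO)=C(C)[C@H]1C | intermediate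
7 | [(3R,4S)-4-{[tert-butyl(dimethyl)silyl]oxy}-2,3-dimethylcyclohex-1-en-1-yl]methyl methanesulfonate (not isolated) | CC(C)(C)[Si](C)(C)O[C@H]1CCC(COS(C)(=O)=O)=C(C)[C@H]1C | intermediate
8 | tributyl{[(3R,4S)-4-{[tert-butyl(dimethyl)silyl]oxy}-2,3-dimethylcyclohex-1-en-1-yl]methyl}stannane | CC(C)(C)[Si](C)(C)O[C@H]1CCC(C[Sn](CCCC)(CCCC)CCCC)=C(C)[C@H]1C | intermediate
9 | methyl 3,3-dimethoxypropanoate | COC(=O)CC(OC)OC | starting material
10 | methyl 2-(dimethoxymethyl)-3-hydroxy-3-methylbutanoate (racemic) | COC(=O)C(C(OC)OC)C(C)(C)O | intermediate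
11 | methyl (2E)-3-methoxy-2-{2-[(triethylsilyl)oxy]propan-2-yl}prop-2-enoate | CO/C=C(/C(=O)OC)C(C)(C)O[Si](CC)(CC)CC | intermediate
12 | potassium (2E)-3-methoxy-2-{2-[(triethylsilyl)oxy]propan-2-yl}prop-2-enoate (not isolated) | [K+].CO/C=C(/C(=O)[O-])C(C)(C)O[Si](CC)(CC)CC | intermediate
13 | (2E)-3-methoxy-2-{2-[(triethylsilyl)oxy]propan-2-yl}prop-2-enoyl chloride | CO/C=C(/C(=O)Cl)C(C)(C)O[Si](CC)(CC)CC | intermediate
14 | (3E)-1-[(3R,4S)-4-{[tert-butyl(dimethyl)silyl]oxy}-2,3-dimethylcyclohex-1-en-1-yl]-4-methoxy-3-{2-[(triethylsilyl)oxy]propan-2-yl}but-3-en-2-one (not isolated) | CC(C)(C)[Si](C)(C)O[C@H]1CCC(CC(=O)/C(=C/OC)C(C)(C)O[Si](CC)(CC)CC)=C(C)[C@H]1C | intermediate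
15 | (4aR,5R,6S)-6-{[tert-butyl(dimethyl)silyl]oxy}-4a,5-dimethyl-3-{2-[(triethylsilyl)oxy]propan-2-yl}-5,6,7,8-tetrahydronaphthalen-2(4aH)-one | CC(C)(C)[Si](C)(C)O[C@H]1CCC2=CC(=O)C(C(C)(C)O[Si](CC)(CC)CC)=C[C@]2(C)[C@H]1C | intermediate
16 | (4aR,5R,6S)-6-hydroxy-3-(2-hydroxypropan-2-yl)-4a,5-dimethyl-5,6,7,8-tetrahydronaphthalen-2(4aH)-one | O[C@H]1CCC2=CC(=O)C(C(C)(C)O)=C[C@]2(C)[C@H]1C | intermediate
17 | prop-2-yn-1-ol | OCC#C | starting material
18 | (2Z)-3-iodo-2-methylprop-2-en-1-ol | I/C=C(/C)CO | intermediate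
19 | (2Z)-3-iodo-2-methylprop-2-enoic acid | I/C=C(/C)C(=O)O | intermediate
20 | (2Z)-2-methyl-3-(methylsulfanyl)prop-2-enoic acid | CS/C=C(/C)C(=O)O | intermediate
21 | (1R,2R,8aR)-7-(2-hydroxypropan-2-yl)-1,8a-dimethyl-6-oxo-1,2,3,4,6,8a-hexahydronaphthalen-2-yl (2Z)-2-methyl-3-(methylsulfanyl)prop-2-enoate | CS/C=C(/C)C(=O)O[C@@H]1CCC2=CC(=O)C(C(C)(C)O)=C[C@]2(C)[C@H]1C | target

Total step count: 14. Longest linear sequence: 8 steps (1, 2, 3, 4, 5, 9, 10, 14).

Steps most likely to fail

Step 9. The acyl group may be delivered to the hindered allyl terminus, the allylstannane may be protodestannylated before coupling, or the ring closure may be reversed by re-addition of methoxide to C8. The fallback forms the two bonds in separate operations through a sulfonyl-stabilised carbanion. It sets out from 6: the alcohol is converted through its methanesulfonate (nBuLi, MsCl, THF, −78 °C) with PhSO2Na in DMF into {[(3R,4S)-4-{[tert-butyl(dimethyl)silyl]oxy}-2,3-dimethylcyclohex-1-en-1-yl]methanesulfonyl}benzene F1. Its α-carbanion (LiN(iPr)2, 2 equiv, THF, −78 °C) is acylated by 13 at the sulfonyl-bearing carbon to give (3E)-1-(benzenesulfonyl)-1-[(3R,4S)-4-{[tert-butyl(dimethyl)silyl]oxy}-2,3-dimethylcyclohex-1-en-1-yl]-4-methoxy-3-{2-[(triethylsilyl)oxy]propan-2-yl}but-3-en-2-one F2. Reductive desulfonylation with Al(Hg) in wet THF at 0 °C gives isolated 14, which KN(SiMe3)2 (THF, −78 → 0 °C) cyclises as in the second stage of step 9; the route is rejoined at 15.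

Step 2. Enantiomer discrimination by the ruthenium hydride may be weak for this ketone without an aryl group, racemisation of 3 may be slower than its reduction, and 3 may drift back to the unreactive conjugated enone 2. The fallback replaces the dynamic resolution by a diastereoselective reduction and an enzymatic kinetic resolution. It sets out from 2: deconjugated ketone 3 is isolated (LiN(iPr)2, then AcOH, −78 °C) and reduced with LiBH(sBu)3 (THF, −78 °C) to the racemic cis alcohol, that is 4 together with its enantiomer ethyl (3S,4R)-4-hydroxy-2,3-dimethylcyclohex-1-ene-1-carboxylate F3. Burkholderia cepacia lipase with vinyl acetate (tert-butyl methyl ether, 30 °C) should acetylate the (4R) alcohol faster (Kazlauskas rule) to ethyl (3S,4R)-4-(acetyloxy)-2,3-dimethylcyclohex-1-ene-1-carboxylate F4, which is separated; the unreacted alcohol is 4, where the route is rejoined.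

Step 14. On this hindered secondary alcohol next to the C1 methyl, elimination toward C3 or esterification with retention through an acyloxyphosphonium pathway may compete with the SN2 inversion. The fallback separates activation and displacement. It sets out from 16: MsCl and Et3N (CH2Cl2, −20 °C) give (1R,2S,8aR)-7-(2-hydroxypropan-2-yl)-1,8a-dimethyl-6-oxo-1,2,3,4,6,8a-hexahydronaphthalen-2-yl methanesulfonate F5, and the caesium salt of 20 (Cs2CO3, DMF, 40 °C) displaces the sulfonate with inversion; the route is rejoined at 21.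

Further compounds
F1 | step 9 | {[(3R,4S)-4-{[tert-butyl(dimethyl)silyl]oxy}-2,3-dimethylcyclohex-1-en-1-yl]methanesulfonyl}benzene | CC(C)(C)[Si](C)(C)O[C@H]1CCC(CS(=O)(=O)c2ccccc2)=C(C)[C@H]1C
F2 | step 9 | (3E)-1-(benzenesulfonyl)-1-[(3R,4S)-4-{[tert-butyl(dimethyl)silyl]oxy}-2,3-dimethylcyclohex-1-en-1-yl]-4-methoxy-3-{2-[(triethylsilyl)oxy]propan-2-yl}but-3-en-2-one (both epimers at C1 of the chain) | CC(C)(C)[Si](C)(C)O[C@H]1CCC(C(C(=O)/C(=C/OC)C(C)(C)O[Si](CC)(CC)CC)S(=O)(=O)c2ccccc2)=C(C)[C@H]1C
F3 | step 2 | ethyl (3S,4R)-4-hydroxy-2,3-dimethylcyclohex-1-ene-1-carboxylate (enantiomer of 4, formed as the racemate with 4) | O[C@@H]1CCC(C(=O)OCC)=C(C)[C@@H]1C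
F4 | step 2 | ethyl (3S,4R)-4-(acetyloxy)-2,3-dimethylcyclohex-1-ene-1-carboxylate | CC(=O)O[C@@H]1CCC(C(=O)OCC)=C(C)[C@@H]1C
F5 | step 14 | (1R,2S,8aR)-7-(2-hydroxypropan-2-yl)-1,8a-dimethyl-6-oxo-1,2,3,4,6,8a-hexahydronaphthalen-2-yl methanesulfonate | CS(=O)(=O)O[C@H]1CCC2=CC(=O)C(C(C)(C)O)=C[C@]2(C)[C@H]1C
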